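**One-step world.** A single step from starting material to target would climb to a plateau, but the north-west run reads 67.7% at 0.833 h and 27.7% at 3.00 h, so a second step consumes target.

- north-west: starting material 0.050 M; gas phase 10 mM (held); protic impurity 1 mM; the very flask that is asked about, followed so far
- flask: starting material 0.050 M; gas phase 10 mM (held); protic impurity 1.00 mM; time 3.0 h

north-west run (percent of the starting material charged)

| time / h | target / % |
|---|---|
| 0.250 | 42.3 |
| 0.417 | 57.8 |
| 0.833 | 67.7 |
| 1.50 | 55.3 |
| 3.00 | 27.7 |

(readings scatter by 1 percentage point)

- Wednesday's: at 3.0 h take out 90% of the target then present, then wait 6.0 h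
- Monday's: change nothing and wait 6.0 h more
- Sunday's: at 3.0 h add starting material, 50.0% of the amount charged, then wait 6.0 h

- what is taken out of target is counted as made
- the earlier runs were read with a standard deviation of 1 percentage point
- at the start none of the gas phase is in solution
- additions bring no volume worth counting

* target, in percent of the starting material first charged, at 3.0 h
* the remedy with the largest gain of target, or "none" below 2 percentage points (Wednesday's / Monday's / Sunday's / none)
* target present, with what was taken out counted in, in percent of the starting material first charged, after Wednesday's
* target present, with what was taken out counted in, in percent of the starting material first charged, after Sunday's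

**Hand chain.** The answer to "now" is the last reading, 27.7%, with a scatter of 1 percentage point. The first reading, counted as starting material spent, gives a rough feed constant 2.20 h⁻¹. The last two readings give a first loss constant 0.461 h⁻¹. Because the feed is faster, the late flask can be reckoned as a pseudo-first-order tail with the feed taken as finished. Over 6.0 h, target then keeps 6.30%. Wednesday's reaches 25.1%, Sunday's 5.73% and Monday's 1.74%, each lower than the reading , so this reckoning commits to none.

**Weak link.** At 1.50 h the feed still runs, so that reading stands below the pure tail, which the feed constant puts at 60.0%. The loss constant, the first-order rate at which target disappears once the feed has ended, becomes 0.515 h⁻¹. Target now keeps 4.55% over the wait, and Sunday's falls to 4.23%, while the verdict stands.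

**The forecast.** The forecast gives 27.8%, 25.2% for Wednesday's, 4.5% for Sunday's and none as best remedy, on the ground of “both steps pseudo-first-order with the gas held constant”. Its Sunday figure lies above the one reckoned here.

**The result.** The flask holds 27.1% of target; Wednesday's gives 24.5%, Sunday's 4.37%, and the best remedy is none.

    gas phase ⇌ dissolved gas, rate k1*(csat - [dissolved gas]) (kL = 0.158 s⁻¹)
    starting material + protic impurity → quenched substrate (k = 1.71 L mol⁻¹ s⁻¹)
    dissolved gas ⇌ dormant form (K = 2.20, k = 1.61 × 10⁻⁴ s⁻¹)
    starting material + dissolved gas → target (k = 0.0715 L mol⁻¹ s⁻¹)
    dissolved gas + target → over-reacted product (k = 0.0140 L mol⁻¹ s⁻¹)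

**Half-life against wait.** In the flask, target has a half-life of 1.4 h by the step from dissolved gas + target to over-reacted product at 3.00 h, far shorter than the wait of 6.0 h, and Monday's loses 26 points of the 27.1% while the loss constant leaves 1.23%. For the neighbour flask left until 8.0 h, the same constant carries the target of 27.1% forward by 5.00 h to 2.06%, and that flask holds 2.19% of target.

(The runs were computed from invented constants; noise was put on by code.)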